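## Structural features

The target (10) is a twofold-symmetric dimer of the aurone type: two 6-hydroxy-1-benzofuran-3(2H)-one units (benzo ring A fused to the five-membered oxygen ring C) are joined directly through their exocyclic carbons Cα and Cα', and each of these carbons also carries a 3,4-dihydroxyphenyl ring B. The core is therefore a fully substituted 2,3-diarylbuta-1,3-diene, flanked on each side by O1 and the C3 ketone, with no hydrogen on any of the four olefinic carbons. There is no stereocentre; the stereochemical content lies in the two tetrasubstituted C2=Cα bonds, both Z, with ring B trans to O1 (on the carbonyl side) and the partner half cis to O1. The fragile parts are the six phenols (two of them catechols, easily oxidised) and the two push–pull enones, whose C2=Cα bonds can lose their geometry under strong acid or light because ring B stabilises positive charge at Cα. The real difficulty is to build two adjacent tetrasubstituted enol-ether double bonds of defined geometry together with the hindered Cα–Cα' bond, which condensation chemistry of benzofuranones cannot do. The key step uses the trans relation of O1 and ring B on each C2=Cα bond, which is what anti addition of a phenol oxygen and an aryl group across a C≡C bond produces; the Cα–Cα' bond then maps onto the central σ-bond of a conjugated 1,3-diyne, and C3 is carried as a carbinol.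

## Logic of the disconnections

10 ⇒ 9. The six phenolic O–CH2Ph bonds are cut. The free phenols and catechols of 10 would not survive the oxidant, the base or the palladium chemistry of the earlier steps, so all six are masked to the end. Benzyl ethers are preferred to methyl ethers because they can be cleaved at −78 °C by a boron Lewis acid with an arene cation trap. A sixfold demethylation would need long exposure to a strong Lewis acid near ambient temperature and would endanger the Z,Z enones. The gain is a substrate with only inert spectator oxygens. The demand is a deprotection that neither isomerises the double bonds nor benzylates the electron-rich rings.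

9 ⇒ 8. The oxidation level at C3 and C3' is changed from ketone to secondary carbinol. With the ketones in place the alkyne precursor would be an ynone, a Michael acceptor that prefers six-membered (chromone-type) closure; the carbinol removes this pathway. The gain is a propargylic alcohol that comes from simple acetylide addition. The demand is a neutral oxidant selective for allylic/benzylic alcohols, and non-acidic handling of 8, whose C3–OH is benzylic, allylic and para to an alkoxy group and therefore ionises easily. The configuration at C3 is irrelevant.

8 ⇒ 4 + 6 (through 7). The bonds cut are O1–C2, O1'–C2', Cα–C(ring B) and Cα'–C(ring B'). The trans placement of O1 and ring B on each double bond is what anti addition across an alkyne produces, and the Cα–Cα' bond is already the central bond of the diyne 4. One operation then forms two rings, four bonds and both double-bond geometries from a symmetric, acyclic precursor and two molecules of a simple aryl iodide. The demands are 5-exo rather than 6-endo closure, oxypalladation that is faster than carbopalladation or plain hydroalkoxylation, and a second cycle on the more hindered enyne 7.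

4 ⇒ 3. The central C(sp)–C(sp) bond is cut, which halves the molecule into two identical molecules of 3. The forward reaction is an oxidative alkyne homocoupling that consumes two molecules of 3 for each molecule of 4. The demand is tolerance of the free phenol and carbinol of 3. The mixture of diastereomers that results is of no consequence.

3 ⇒ 1 + 2. The bond between the carbinol carbon and the alkyne is cut, leading to two commercial materials. The forward step needs an excess of 2, because the phenol of 1 consumes one equivalent, and needs no stereocontrol.

6 ⇒ 5. The C–I bond is cut. Because 5 is symmetric, the two positions para to oxygen are equivalent, so electrophilic iodination can give only one mono-iodide. The demand is to stop at mono-substitution.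

## Other disconnections considered

Alternative 1: The cut is at the two Cα–aryl bonds, after each enone has been retro-converted into a 3-methoxybenzofuran bearing a tertiary carbinol at Cα. The forward key step is a twofold addition of (3,4-dimethoxyphenyl)magnesium bromide A2 to the vicinal diketone 1,2-bis(3,6-dimethoxy-1-benzofuran-2-yl)ethane-1,2-dione A1, to give the fully substituted glycol A3. Acid would then have to ionise both tertiary hydroxyl groups and hydrolyse the two enol methyl ethers to reveal the enones.
- In its favour: carbonyl addition is standard chemistry, ring B enters last, the Cα–Cα' bond is present from the start in A1, and no transition metal is needed.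
- Against it here: the C2=Cα geometry would be fixed only in the ionisation/hydrolysis, by thermodynamics rather than by mechanism. A3 is a 1,2-diol disposed to pinacol-type aryl or heteroaryl shifts under the same acid. The second Grignard addition meets a hindered ketone next to a magnesium alkoxide. A sixfold ether cleavage still remains.
- Comparison: on mechanism, the key step of this alternative is better precedented than the cascade chosen here, and that is a point for the alternative. On step economy the two are about equal, since A1 requires a 3-alkoxybenzofuran to be made, metallated and joined to an oxalyl unit. On structure the chosen plan is stronger, because both double-bond geometries follow from the bond-forming event itself.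

Alternative 2: The cut is at O1–C2 and O1'–C2', with the C2 and C2' carbons tied together instead through a furan oxygen, so that the furan C2–C3 and C4–C5 bonds are the two C2=Cα bonds of the target. The forward key step is an acid-catalysed, dehydrating ring exchange of 2,5-bis(2-hydroxy-4-methoxybenzoyl)-3,4-bis(3,4-dimethoxyphenyl)furan A4. Each ortho phenol would add to the furan carbon bearing its own aroyl group, the furan C–O bonds would open, and the ring oxygen would leave as water. This would give the target's hexamethyl ether A5 directly at the ketone oxidation level.
- In its favour: A4 is a robust, symmetric aromatic compound accessible by ordinary furan arylation and acylation. The whole carbon skeleton exists before the key step, and neither metal nor redox step follows. On the oxidation-state count this alternative is better than the chosen plan, which needs a separate oxidation. If the Z,Z form is the thermodynamic isomer, it would be the equal of the chosen plan on geometry, since the acid medium allows equilibration.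
- Against it here: the step sacrifices furan aromaticity. It relies on hydrogen-bonded, weakly nucleophilic phenols attacking the acyl-bearing carbon of a 2-acylfuran, for which there is no close analogy. It offers no kinetic control of geometry. It exposes the product to hot acid.
- Comparison: on step economy the saving of one oxidation is offset by the four or five steps needed for A4, so the two plans are about level. On mechanism the chosen plan rests on closer analogy.

Alternative 3: The cut is at O1–C7a and C3–C3a on both sides, so ring A is removed as an aryne and each C2–C3 unit reverts to an enol ester. The forward key step is fluoride-triggered release of the unsymmetrical aryne from 2-bromo-4-methoxy-6-(trimethylsilyl)phenyl trifluoromethanesulfonate A7 in the presence of the bis-enol dimethyl (2Z,4Z)-2,5-dihydroxy-3,4-bis(3,4-dimethoxyphenyl)hexa-2,4-dienedioate A6. Each enolate oxygen would add to the aryne and the resulting aryl anion would close onto the neighbouring ester, giving the 4,4'-dibromide A8.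
- In its favour: the central C4 unit with both rings B comes from the oxidative dimerisation of a simple arylpyruvate enol. Ring A is attached last. Four bonds and two rings are formed in one step, which is equal to the chosen key step. The ketone level is reached directly, which is better than the chosen plan on that count.
- Against it here: enolates usually attack arynes through carbon or insert into C–C bonds rather than O-arylate. The enol geometry that would have to become Z,Z is mobile through the keto tautomer. The bromine serves only to direct the aryne addition and must later be removed reductively in the presence of the diene. A7 is itself a multistep aryne precursor.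
- Comparison: on structure and mechanism the chosen plan gives firmer control of regiochemistry and geometry. On step economy the alternative is longer once A6, A7 and the debromination are counted.

Key step: step 4

Assumption: the carbinol centres are formed without control (3 racemic; 4 and 8 as mixtures of meso and racemic diastereomers, 7 likewise as a diastereomer mixture); step 5 removes them, so the mixtures are carried forward and the meso form, or for 7 the form derived from it, is drawn.

## Route

Step 1
Reactants: 1 4-(benzyloxy)-2-hydroxybenzaldehyde; 2 ethynylmagnesium bromide
Product: 3 5-(benzyloxy)-2-(1-hydroxyprop-2-yn-1-yl)phenol (racemic)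
Conditions: 2 (3.2 equiv, 0.5 M in THF), THF, 0 °C to rt; then sat. aq NH4Cl; chromatography on Et3N-deactivated silica
Reagents that add atoms: none
Why: 1,2-addition of an alkynyl Grignard reagent to an aldehyde; the first equivalent of 2 only deprotonates the phenol, the magnesium phenoxide then chelates and activates the aldehyde, and the new carbinol centre forms without control (racemic), which is acceptable because step 5 destroys it.

Step 2
Reactants: 3 5-(benzyloxy)-2-(1-hydroxyprop-2-yn-1-yl)phenol
Product: 4 1,6-bis[4-(benzyloxy)-2-hydroxyphenyl]hexa-2,4-diyne-1,6-diol (meso form drawn)
Conditions: CuCl (10 mol %), TMEDA (20 mol %), air, acetone, rt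
Reagents that add atoms: 5-(benzyloxy)-2-(1-hydroxyprop-2-yn-1-yl)phenol (second molecule of 3), C#CC(O)c1ccc(OCc2ccccc2)cc1O
Why: Glaser–Hay oxidative homocoupling, in which two molecules of 3 are joined at their terminal alkyne carbons and the oxygen of air takes up the two alkyne hydrogens as water: the terminal alkyne forms an alkynylcopper species (monovalent copper) with CuCl–TMEDA, which dimerises oxidatively while air turns the copper over. Secondary propargylic alcohols are standard substrates and the carbinol centres are untouched, so a statistical mixture of meso and racemic 4 is expected.

Step 3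
Reactants: 5 1,2-bis(benzyloxy)benzene
Product: 6 1,2-bis(benzyloxy)-4-iodobenzene
Conditions: NIS (1.05 equiv), TFA (0.3 equiv), MeCN, rt, dark
Reagents that add atoms: N-iodosuccinimide, O=C1CCC(=O)N1I
Why: Electrophilic aromatic iodination para to an alkoxy group; the two open para positions of the symmetric diether are equivalent and the ortho positions are shielded, so a single mono-iodide is expected and the benzyl ethers are inert to catalytic acid at rt.

Step 4
Reactants: 4 1,6-bis[4-(benzyloxy)-2-hydroxyphenyl]hexa-2,4-diyne-1,6-diol; 6 1,2-bis(benzyloxy)-4-iodobenzene
Product: 8 (2Z,2'Z)-2,2'-{1,2-bis[3,4-bis(benzyloxy)phenyl]ethane-1,2-diylidene}bis[6-(benzyloxy)-2,3-dihydro-1-benzofuran-3-ol] (meso form drawn), via mono-cyclised aryl enyne 7 (not isolated)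
Conditions: 6 (2.5 equiv), Pd(PPh3)4 (10 mol %), K2CO3 (4 equiv), degassed MeCN, 60 °C, argon; filtration through basic alumina, no acid contact
Reagents that add atoms: 1,2-bis(benzyloxy)-4-iodobenzene (second molecule of 6), Ic1ccc(OCc2ccccc2)c(OCc2ccccc2)c1
Why: Proposed new method: oxidative addition of 6 to zerovalent palladium gives ArPdI(PPh3)2 (divalent palladium), which binds one alkyne of 4 as a π-complex; the phenoxide formed by K2CO3 attacks the alkyne carbon next to the carbinol on the face opposite the metal, and the σ-alkenyl(aryl)palladium species so formed eliminates reductively with retention, placing the aryl group on Cα trans to O1 and returning zerovalent palladium to give 7, which repeats the cycle on its remaining alkyne with a second molecule of 6. The closest known reaction type is the palladium-catalysed cyclisation–coupling of alkynes bearing a tethered oxygen nucleophile (2-alkynylphenols, alkynols, alkynoic acids) with aryl halides, together with the 5-exo cyclisation of 2-(1-hydroxyprop-2-ynyl)phenols; the new element is the twofold use on a conjugated 1,3-diyne. Each of the two oxygen rings closes 5-exo-dig by attack of the phenol oxygen on C2. No stereocentre is created; the two C2=Cα geometries follow from anti-oxypalladation plus stereoretentive reductive elimination, so both should be Z with ring B trans to O1. The step needs 5-exo over 6-endo closure, which the sp3 carbinol between ring A and the alkyne secures geometrically and the conjugated second alkyne reinforces electronically, since attack at C2 leaves the metal on the carbon next to the other π-system. It also needs oxypalladation to outrun syn-carbopalladation and base-induced hydroalkoxylation, which an excess of 6, a free phenoxide and moderate temperature should favour. The carbinol centres of 4 are spectators.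

Step 5
Reactants: 8 (2Z,2'Z)-2,2'-{1,2-bis[3,4-bis(benzyloxy)phenyl]ethane-1,2-diylidene}bis[6-(benzyloxy)-2,3-dihydro-1-benzofuran-3-ol]
Product: 9 (2Z,2'Z)-2,2'-{1,2-bis[3,4-bis(benzyloxy)phenyl]ethane-1,2-diylidene}bis[6-(benzyloxy)-1-benzofuran-3(2H)-one]
Conditions: activated MnO2 (20 equiv), powdered K2CO3, CH2Cl2, rt
Reagents that add atoms: none
Why: MnO2 oxidises allylic and benzylic alcohols selectively under neutral heterogeneous conditions, the established way of converting 2-arylidene-2,3-dihydrobenzofuran-3-ols into aurones; both carbinol centres are removed, benzyl ethers and enol ethers are inert, and the Z,Z geometry is not touched.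

Step 6
Reactants: 9 (2Z,2'Z)-2,2'-{1,2-bis[3,4-bis(benzyloxy)phenyl]ethane-1,2-diylidene}bis[6-(benzyloxy)-1-benzofuran-3(2H)-one]
Product: 10 (2Z,2'Z)-2,2'-[1,2-bis(3,4-dihydroxyphenyl)ethane-1,2-diylidene]bis[6-hydroxy-1-benzofuran-3(2H)-one]
Conditions: BCl3 (1 M in CH2Cl2, 12 equiv), pentamethylbenzene (18 equiv), CH2Cl2, −78 °C; quench with CHCl3–MeOH at −78 °C; Sephadex LH-20, argon, dark
Reagents that add atoms: none
Why: Lewis-acid cleavage of aryl benzyl ethers by BCl3 at low temperature, with pentamethylbenzene as a non-coordinating trap that captures the benzyl cations by Friedel–Crafts alkylation so the electron-rich rings of the product are not C-benzylated; the enones should survive at −78 °C with their geometry intact, and no stereocentre is involved.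

## Compound list

1 | 4-(benzyloxy)-2-hydroxybenzaldehyde | O=Cc1ccc(OCc2ccccc2)cc1O | starting material
2 | ethynylmagnesium bromide | C#C[Mg]Br | starting material
3 | 5-(benzyloxy)-2-(1-hydroxyprop-2-yn-1-yl)phenol (racemic) | C#CC(O)c1ccc(OCc2ccccc2)cc1O | intermediate
4 | 1,6-bis[4-(benzyloxy)-2-hydroxyphenyl]hexa-2,4-diyne-1,6-diol (meso (1R,6S) form drawn; formed together with the racemic form) | O(Cc1ccccc1)c1ccc([C@@H](O)C#CC#C[C@@H](O)c2ccc(OCc3ccccc3)cc2O)c(O)c1 | intermediate
5 | 1,2-bis(benzyloxy)benzene | C(Oc1ccccc1OCc1ccccc1)c1ccccc1 | starting material
6 | 1,2-bis(benzyloxy)-4-iodobenzene | Ic1ccc(OCc2ccccc2)c(OCc2ccccc2)c1 | intermediate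
7 | mono-cyclised aryl enyne, 5-(benzyloxy)-2-{(4Z)-4-[6-(benzyloxy)-3-hydroxy-1-benzofuran-2(3H)-ylidene]-4-[3,4-bis(benzyloxy)phenyl]-1-hydroxybut-2-yn-1-yl}phenol (relative configuration derived from meso-4; not isolated) | O[C@H]1/C(=C(/C#C[C@@H](O)c2ccc(OCc3ccccc3)cc2O)c2ccc(OCc3ccccc3)c(OCc3ccccc3)c2)Oc2cc(OCc3ccccc3)ccc21 | intermediate
8 | (2Z,2'Z)-2,2'-{1,2-bis[3,4-bis(benzyloxy)phenyl]ethane-1,2-diylidene}bis[6-(benzyloxy)-2,3-dihydro-1-benzofuran-3-ol] (meso (3R,3'S) form drawn) | O[C@H]1/C(=C(/C(=C2\Oc3cc(OCc4ccccc4)ccc3[C@@H]2O)c2ccc(OCc3ccccc3)c(OCc3ccccc3)c2)c2ccc(OCc3ccccc3)c(OCc3ccccc3)c2)Oc2cc(OCc3ccccc3)ccc21 | intermediate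
9 | (2Z,2'Z)-2,2'-{1,2-bis[3,4-bis(benzyloxy)phenyl]ethane-1,2-diylidene}bis[6-(benzyloxy)-1-benzofuran-3(2H)-one] | O=C1/C(=C(/C(=C2\Oc3cc(OCc4ccccc4)ccc3C2=O)c2ccc(OCc3ccccc3)c(OCc3ccccc3)c2)c2ccc(OCc3ccccc3)c(OCc3ccccc3)c2)Oc2cc(OCc3ccccc3)ccc21 | intermediate
10 | (2Z,2'Z)-2,2'-[1,2-bis(3,4-dihydroxyphenyl)ethane-1,2-diylidene]bis[6-hydroxy-1-benzofuran-3(2H)-one] | O=C1/C(=C(/C(=C2\Oc3cc(O)ccc3C2=O)c2ccc(O)c(O)c2)c2ccc(O)c(O)c2)Oc2cc(O)ccc21 | target

## Step count and least certain steps

Total step count: 6. Longest linear sequence: 5 steps (steps 1, 2, 4, 5 and 6 from 1); step 3 prepares the coupling partner 6 on a side branch.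

Step 4 (key step, proposed new method). Several processes may compete:
- cyclisation without arylation, by base- or palladium-induced hydroalkoxylation of the electrophilic diyne or by protodepalladation;
- syn-carbopalladation of the diyne by ArPdI(PPh3)2, which would scramble the geometry or lead to oligomers;
- stalling after the first cycle, because the remaining alkyne of 7 is hindered and conjugated to an electron-rich enol ether;
- palladium-mediated dehydrogenation of a propargylic carbinol before ring closure, with the aryl iodide as hydrogen acceptor, which would open the six-membered closure.

The cause is that two consecutive, increasingly congested cycles are required on a substrate class for which only the single event has analogy. The fallback separates C–O from C–C bond formation and uses known reactions. Setting out from 4, twofold iodocyclisation (I2, NaHCO3, MeCN, 0 °C; anti iodo-etherification, 5-exo-dig) should give the bis(alkenyl iodide) (2E,2'E)-2,2'-(1,2-diiodoethane-1,2-diylidene)bis[6-(benzyloxy)-2,3-dihydro-1-benzofuran-3-ol] F1, with each iodine trans to O1. A twofold Suzuki–Miyaura coupling of F1 with two equivalents of commercial [3,4-bis(benzyloxy)phenyl]boronic acid (Pd(PPh3)4, K2CO3, dioxane–water, 70 °C), which proceeds with retention at the alkenyl carbon, comes back to the route at 8.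

Step 2. Copper, amine and oxygen may oxidise the electron-rich free phenol (oxidative phenol coupling) in competition with alkyne dimerisation. The ortho phenol may also cyclise onto the copper-activated alkyne, and the sensitive ortho-hydroxybenzylic carbinol may ionise. The cause is that the phenol needed for step 4 is unprotected under oxidising conditions. The fallback masks both hydroxyl groups for the coupling. Setting out from 3, silylation (TBSCl, imidazole, DMF) should give [5-(benzyloxy)-2-{1-[(tert-butyldimethylsilyl)oxy]prop-2-yn-1-yl}phenoxy](tert-butyl)dimethylsilane F2. The same Glaser–Hay coupling, now joining two molecules of this bis-silyl ether, should then give 1,6-bis{4-(benzyloxy)-2-[(tert-butyldimethylsilyl)oxy]phenyl}-1,6-bis[(tert-butyldimethylsilyl)oxy]hexa-2,4-diyne F3. Desilylation with TBAF buffered by AcOH (THF, 0 °C) comes back to the route at 4.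

Step 6. Three things may go wrong. Liberated benzyl cations may alkylate the electron-rich rings if trapping is too slow. The 6-benzyloxy groups, whose oxygen is conjugated to the ketone, may cleave incompletely. Lewis-acid complexation of the C3 carbonyl may allow rotation about C2=Cα and loss of the Z,Z geometry. The free hexaphenol may also oxidise in air during work-up. The fallback replaces the Lewis-acid cleavage by a neutral reductive one. Setting out from 9, hydrogenolysis of the six benzyl ethers (Pd(OH)2/C, H2 at 1 atm or 1,4-cyclohexadiene, THF–MeOH, rt) is followed closely and stopped after O-debenzylation; the twisted tetrasubstituted diene is expected to be reduced more slowly than the benzyl ethers are cleaved. It comes back to the route at 10 and makes no new compound.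

Step 5. The C3–OH groups of 8 may ionise on any acidic surface (silica, the oxidant itself), followed by allylic transposition and aromatisation to benzofurans; the oxidation may also stop at the keto-alcohol if solubility drops. The cause is that these carbinols are benzylic, allylic and para to an alkoxy group. The fallback avoids isolating 8. Setting out from 4, the cascade of step 4 is run as before. Once 4 and 7 are consumed, 2-bromomesitylene and more K2CO3 are added and the temperature is raised (DMF, 100 °C). The catalyst derived from Pd(PPh3)4 that is already present then dehydrogenates the secondary carbinols through a palladium alkoxide, β-hydride elimination and reductive elimination of the arene, which is the known palladium-catalysed oxidation of alcohols with an aryl halide as hydrogen acceptor. It comes back to the route at 9 and makes no new compound.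

## Further compounds

F1 | step 4 | (2E,2'E)-2,2'-(1,2-diiodoethane-1,2-diylidene)bis[6-(benzyloxy)-2,3-dihydro-1-benzofuran-3-ol] (meso form drawn) | O[C@H]1/C(=C(/C(=C2\Oc3cc(OCc4ccccc4)ccc3[C@@H]2O)I)I)Oc2cc(OCc3ccccc3)ccc21
F2 | step 2 | [5-(benzyloxy)-2-{1-[(tert-butyldimethylsilyl)oxy]prop-2-yn-1-yl}phenoxy](tert-butyl)dimethylsilane (racemic) | C#CC(O[Si](C)(C)C(C)(C)C)c1ccc(OCc2ccccc2)cc1O[Si](C)(C)C(C)(C)C
F3 | step 2 | 1,6-bis{4-(benzyloxy)-2-[(tert-butyldimethylsilyl)oxy]phenyl}-1,6-bis[(tert-butyldimethylsilyl)oxy]hexa-2,4-diyne (meso form drawn) | O(Cc1ccccc1)c1ccc([C@@H](O[Si](C)(C)C(C)(C)C)C#CC#C[C@@H](O[Si](C)(C)C(C)(C)C)c2ccc(OCc3ccccc3)cc2O[Si](C)(C)C(C)(C)C)c(O[Si](C)(C)C(C)(C)C)c1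
F0 | step 6 | none | none
F0 | step 5 | none | none
A1 | alternative 1 | 1,2-bis(3,6-dimethoxy-1-benzofuran-2-yl)ethane-1,2-dione | COc1ccc2c(OC)c(C(=O)C(=O)c3oc4cc(OC)ccc4c3OC)oc2c1
A2 | alternative 1 | (3,4-dimethoxyphenyl)magnesium bromide | COc1ccc([Mg]Br)cc1OC
A3 | alternative 1 | 1,2-bis(3,6-dimethoxy-1-benzofuran-2-yl)-1,2-bis(3,4-dimethoxyphenyl)ethane-1,2-diol (meso form drawn) | COc1ccc2c(OC)c([C@@](O)(c3ccc(OC)c(OC)c3)[C@@](O)(c3ccc(OC)c(OC)c3)c3oc4cc(OC)ccc4c3OC)oc2c1
A4 | alternative 2 | 2,5-bis(2-hydroxy-4-methoxybenzoyl)-3,4-bis(3,4-dimethoxyphenyl)furan | COc1ccc(C(=O)c2oc(C(=O)c3ccc(OC)cc3O)c(-c3ccc(OC)c(OC)c3)c2-c2ccc(OC)c(OC)c2)c(O)c1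
A5 | alternative 2 | (2Z,2'Z)-2,2'-[1,2-bis(3,4-dimethoxyphenyl)ethane-1,2-diylidene]bis[6-methoxy-1-benzofuran-3(2H)-one] | O=C1/C(=C(/C(=C2\Oc3cc(OC)ccc3C2=O)c2ccc(OC)c(OC)c2)c2ccc(OC)c(OC)c2)Oc2cc(OC)ccc21
A6 | alternative 3 | dimethyl (2Z,4Z)-2,5-dihydroxy-3,4-bis(3,4-dimethoxyphenyl)hexa-2,4-dienedioate | COC(=O)/C(=C(/C(=C(\O)C(=O)OC)c1ccc(OC)c(OC)c1)c1ccc(OC)c(OC)c1)O
A7 | alternative 3 | 2-bromo-4-methoxy-6-(trimethylsilyl)phenyl trifluoromethanesulfonate | COc1cc(Br)c(OS(=O)(=O)C(F)(F)F)c([Si](C)(C)C)c1
A8 | alternative 3 | (2Z,2'Z)-2,2'-[1,2-bis(3,4-dimethoxyphenyl)ethane-1,2-diylidene]bis[4-bromo-6-methoxy-1-benzofuran-3(2H)-one] | O=C1/C(=C(/C(=C2\Oc3cc(OC)cc(Br)c3C2=O)c2ccc(OC)c(OC)c2)c2ccc(OC)c(OC)c2)Oc2cc(OC)cc(Br)c21
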